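Taking the share of Q turned in a given time as a property of the recipe is a pitfall: a first-order flask keeps that share steady across charges, and nothing yet says that these flasks are first-order. These are the flasks, the readings and the questions.

| flask | Q | X | L | time |
|---|---|---|---|---|
| violet | 250 mM | 375 mM | 0.500 mM |  |
| ochre | 100 mM | 225 mM | 0.500 mM |  |
| amber | 250 mM | 375 mM | 1.00 mM |  |
| green | 750 mM | 375 mM | 0.500 mM |  |
| red | 1200 mM | 1900 mM | 0.500 mM | 85 min |

| violet run: time / min | violet run: [Z] / mM | ochre run: time / min | ochre run: [Z] / mM | amber run: time / min | amber run: [Z] / mM | green run: time / min | green run: [Z] / mM |
|---|---|---|---|---|---|---|---|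
| 12 | 32 | 12 | 12 | 12 | 46 | 12 | 58 |
| 24 | 42 | 24 | 27 | 24 | 94 | 24 | 107 |
| 36 | 72 | 36 | 32 | 36 | 129 | 36 | 148 |
| 49 | 98 | 49 | 42 | 49 | 163 | 49 | 204 |
| 61 | 108 | 61 | 57 | 61 | 180 | 61 | 247 |
| 73 | 130 | 73 | 57 | 73 | 198 | 73 | 277 |
| 85 | 146 | 85 | 66 | 85 | 209 | 85 | 309 |

(each reading ± 4 mM)

- Overall: Q + X -> Z, with L as catalyst.
- Constant volume, constant temperature.
- The analysis sees a species whether free or bound.
- An order is taken over about fifteen percent of the charge, up and down.

- how the opening rate goes with [Q] round the charge of the violet run: the exponent of the rate at two percent of Q gone to Z (one fixed amount of Z, the same in the runs compared)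
- how the opening rate goes with [L] round the charge of the violet run: the exponent of the rate at two percent of Q gone to Z
- the ochre run starts with 150 mM less of Q and of X than the violet run, and with no Z. Compared where both hold the same amount of Q, once fifteen percent of what the ochre run was charged with has turned into Z, is the ochre run faster, slower or alike (within a tenth)?
- Z in the red run at 85 min, as a share of the Q charged

The bench rule says that a first-order flask (in Q) turns the same share of its charge in the same time, whatever the charge. The violet run has turned 58.4% of its Q at 85 min, which gives 96.9 min as its charge time, meaning the elapsed time divided by the natural log of the Q charged over the Q still left. Under the rule, the charge time stays the same from flask to flask.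

The ochre run, charged with 0.400 of the violet Q, has turned 66.0% at the same time, so its charge time is 78.8 min, shorter than the violet one. This is a reading, and each ochre point carries a scatter of 4.00% of that charge. The ochre run also holds less X, 225 mM against 375 mM, so this pair differs in two settings at once. Taken as it stands, the charge time of this pair grows as the Q charge to the power 0.226, which gives my own rough estimate of the order in Q, 0.774.

The quantity has a border, found from X charged over Q charged, since one X goes with each Q. In the green run that ratio is 0.500, so X is the limiting reagent there and caps the share at half, and a charge time read late in that run means little. The red run stands at 1.58 and the violet run at 1.50, so both are charged with X in excess of Q, and the cap of the green run does not apply to them.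

The red charge of Q is 4.80 times the violet one, and carrying that power beyond the charges of the runs gives an estimated charge time of 138 min and my estimated share of 46.0% at 85 min.

The forecast gave 0.77 for the order in Q, 1 for the order in L, alike for the ochre comparison with the words “product does nothing much”, and 45% for the red run.

The flask gives 0.72, 1.0, alike and 40.5%.

    L + Q → Dz + J (29.82 M⁻¹ min⁻¹)
    Dz + X → Z + L (293.4 M⁻¹ min⁻¹)
    2 Q ⇌ Q2, settled at all times (1.770 M⁻¹)

The red share of 40.5% means a charge time of 164 min. The pairing of Q into Q2 is the main reason for that low share, since the same red flask without the pairing reaches 70.1%, a charge time of 70.4 min. The green run turns a quarter of its Q charge by 45.2 min, a charge time of 157 min.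

The numbers in the tables were computed from invented constants.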